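Everything rests on making ring A rather than substituting it. Tachrosin is traced back to phenol 15, and 15 to a Danheiser benzannulation of 3-methoxycyclobutenone 10 (supplying C8a, C6, C5, C4a) with ynol ether 8 (C7, C8). In one operation the step forms C8–C8a, C6–C7 and C4a–C8a and closes ring A. It exploits the alternating oxygens on C5, C7 and C8a with the C8 carbon substituent wedged between two of them, a pattern that mirrors the polarity of a vinylketene and a methoxyalkyne. The precursor 8 is 2,2-dimethylfuran-3(2H)-one carrying a methoxyethynyl group at C4', so the crowded C8–C4' bond exists beforehand. The lone C8a hydroxyl then anchors ring C.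

Key step: step 6

Remarks on the chemistry
- **Numbering:** flavone numbers are used for ring A atoms in all intermediates, and primed numbers for the furanone. The target has no stereocentre.
- **Atom map of step 6:** C1, C2, C3 and C4 of 10 become C8a, C6, C5 and C4a. The methoxy-bearing and furanone-bearing alkyne carbons of 8 become C7 and C8.
- **Assumption:** cyclobutane-1,3-dione 9 is bought, stored cold and used as received. Furanone 3 is also sold, in which case step 1 falls away.
- **Handling of C5':** C5'–H is an electrophilic vinylogous formate carbon. Amines open the furanone there and aqueous hydroxide deformylates it. Stannane 7 is therefore isolated free of diethylamine, and ring C is built without hydroxide.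
- **Handling of 15:** the C8a hydroxyl lies within reach of C5'. The oxygen is acetylated and then boron-chelated at once in step 7. It is fully deprotonated in step 8, where opening of the furanone would have to expel a far more basic tertiary alkoxide.

Step 1
Reactants: 1 3-hydroxy-3-methylbutan-2-one
Product: 3 2,2-dimethylfuran-3(2H)-one, via enaminone 2 (not isolated)
Conditions: Me2NCH(OMe)2 (1.3 equiv), PhMe, 100 °C; then AcOH/H2O 4:1, 60 °C
Reagents that add atoms: N,N-dimethylformamide dimethyl acetal, COC(OC)N(C)C
Why: Amide-acetal condensation at the only enolisable methyl group gives the enaminone, acid turns it into a vinylogous iminium ion that the tertiary hydroxyl captures in a 5-exo closure, and loss of dimethylamine gives the 5-unsubstituted 3(2H)-furanone.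

Step 2
Reactants: 3 2,2-dimethylfuran-3(2H)-one
Product: 4 4-iodo-2,2-dimethylfuran-3(2H)-one
Conditions: NIS (1.1 equiv), TFA (10 mol %), MeCN, 0 °C → rt, dark
Reagents that add atoms: N-iodosuccinimide, O=C1CCC(=O)N1I
Why: Electrophilic iodination of a vinylogous ester: C4 is the β-carbon of the ring enol ether, so attack there gives an oxocarbenium ion at C5 that loses the C4 proton and restores conjugation.

Step 3
Reactants: 5 chloroacetaldehyde dimethyl acetal
Product: 7 tributyl(methoxyethynyl)stannane, via lithium methoxyacetylide 6 (not isolated)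
Conditions: Et2NH, n-BuLi (3.1 equiv each), THF, 0 °C; 5, 0 °C → rt; Bu3SnCl (0.95 equiv), −78 °C → rt; bulb-to-bulb distillation
Reagents that add atoms: tributyltin chloride, CCCC[Sn](Cl)(CCCC)CCCC
Why: Amide-base 1,2-eliminations of methanol and then HCl from the chloroacetal, followed by deprotonation, are the standard in-flask source of a lithium alkoxyacetylide, and stannylation gives a neutral, distillable reagent that carries no amine into the coupling.

Step 4
Reactants: 4 4-iodo-2,2-dimethylfuran-3(2H)-one; 7 tributyl(methoxyethynyl)stannane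
Product: 8 4-(methoxyethynyl)-2,2-dimethylfuran-3(2H)-one
Conditions: PdCl2(PhCN)2 (5 mol %), AsPh3 (10 mol %), CuI (10 mol %), NMP, rt; chromatography on K2CO3-doped silica
Reagents that add atoms: none
Why: Stille coupling of an α-iodoenone with an alkynylstannane (the fastest-transferring tin ligand) runs at room temperature without base or amine, which suits both the electrophilic C5 of the furanone and the acid-labile ynol ether, and alkoxyethynylstannanes are established partners for sp2 iodides.

Step 5
Reactants: 9 cyclobutane-1,3-dione
Product: 10 3-methoxycyclobut-2-en-1-one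
Conditions: TMSCHN2 (1.1 equiv), PhMe/MeOH 5:1, 0 °C; used as a concentrated PhMe solution
Reagents that add atoms: (trimethylsilyl)diazomethane, C[Si](C)(C)C=[N+]=[N-]
Why: The dione reacts as its strongly acidic enol (a vinylogous carboxylic acid), so diazoalkane O-methylation is fast at 0 °C and outruns the methanolysis of the strained ring that heating in acidic methanol would favour.

Step 6
Reactants: 8 4-(methoxyethynyl)-2,2-dimethylfuran-3(2H)-one; 10 3-methoxycyclobut-2-en-1-one
Product: 15 4-(2-hydroxy-4,6-dimethoxyphenyl)-2,2-dimethylfuran-3(2H)-one, via vinylketene 11 (not isolated), via vinylcyclobutenone 12 (not isolated), via dienylketene 13 (not isolated), via cyclohexadienone 14 (not isolated)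
Conditions: 8 (1.0 equiv), PhMe (0.3 M), sealed tube, 110 °C, slow addition of 10 (1.3 equiv); then 135 °C until 12 is consumed; neutral silica, product used at once
Reagents that add atoms: none
Why: Heating opens the strained ring of 10 by a conrotatory four-electron electrocyclic reaction to vinylketene 11, whose carbonyl carbon is attacked by the furanone-bearing alkyne carbon of 8 (the β-carbon of the ynol ether, made nucleophilic by the methoxy group), so a regiospecific (2+2) cycloaddition forms C8–C8a and C6–C7 and gives 12. A second four-electron opening of 12 is reversible and leads to dienylketene 13; the isomer with the methoxyvinyl group turned inward closes ring A by a disrotatory six-electron electrocyclisation that forms C4a–C8a, and enolisation of dienone 14 makes the cascade irreversible. The closest known reaction type is the Danheiser benzannulation of cyclobutenones with 1-alkoxyalkynes, including 3-oxygenated cyclobutenones that give resorcinol ethers. No stereocentre is created in 15, since the one sp3 centre of 12 is racemic and disappears on aromatisation. The selectivity needed is the orientation of the (2+2) step, and the polarity of 8 secures it: the C3' carbonyl is only cross-conjugated with the triple bond through C4', so the methoxy group alone decides which alkyne carbon is nucleophilic, the furanone ends up next to the hydroxyl-bearing carbon, and the push–pull C4'=C5' bond is too poor a ketenophile to compete. A methyl ynol ether has no β-hydrogen for retro-ene loss of an alkene at this temperature, and slow addition of 10 keeps 11 dilute, which limits ketene dimerisation and O-acylation of 15.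

Step 7
Reactants: 15 4-(2-hydroxy-4,6-dimethoxyphenyl)-2,2-dimethylfuran-3(2H)-one
Product: 18 4-(3-acetyl-2-hydroxy-4,6-dimethoxyphenyl)-2,2-dimethylfuran-3(2H)-one, via aryl acetate 16 (not isolated), via difluoroboron chelate 17 (not isolated)
Conditions: Ac2O (2.5 equiv), BF3·OEt2 (5 equiv), ClCH2CH2Cl, 0 → 60 °C; then MeOH/H2O, 50 °C
Reagents that add atoms: acetic anhydride, CC(=O)OC(C)=O
Why: Immediate O-acetylation followed by a BF3-promoted Fries rearrangement should place the acetyl group at C4a, the one free carbon beside the C8a oxygen, because only there is the ketone locked as a six-membered difluoroboron chelate (acylation at C6 gives a twisted, unchelated and reversibly formed ketone), and acetyl and then boron keep the C8a oxygen away from C5' throughout.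

Step 8
Reactants: 18 4-(3-acetyl-2-hydroxy-4,6-dimethoxyphenyl)-2,2-dimethylfuran-3(2H)-one; 19 benzoyl chloride
Product: 20 1-[3-(5,5-dimethyl-4-oxo-4,5-dihydrofuran-3-yl)-2-hydroxy-4,6-dimethoxyphenyl]-3-phenylpropane-1,3-dione
Conditions: LiN(SiMe3)2 (3.3 equiv), THF, −78 → −10 °C; 19 (1.05 equiv), −78 °C → rt; ice-cold 1 M HCl
Reagents that add atoms: none
Why: Benzoylation of the lithium phenoxide–enolate dianion is the one-flask form of the O-benzoylation/Baker–Venkataraman sequence (any O-benzoate formed is carried to the same diketone by the excess base), and the bulky, hydroxide-free base spares the furanone, which has no acidic hydrogen.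

Step 9
Reactants: 20 1-[3-(5,5-dimethyl-4-oxo-4,5-dihydrofuran-3-yl)-2-hydroxy-4,6-dimethoxyphenyl]-3-phenylpropane-1,3-dione
Product: 21 tachrosin, 8-(5,5-dimethyl-4-oxo-4,5-dihydrofuran-3-yl)-5,7-dimethoxy-2-phenyl-4H-chromen-4-one
Conditions: H2SO4 (cat.), AcOH, 90 °C
Reagents that add atoms: none
Why: Acid-catalysed cyclodehydration, the closing stage of the Baker–Venkataraman flavone synthesis, proceeds by 6-exo addition of the C8a hydroxyl to the benzoyl carbonyl and loss of water to the aromatic pyrone, while the furanone, itself a product of acid cyclisation, should persist.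

Compound list
1 | 3-hydroxy-3-methylbutan-2-one | CC(=O)C(C)(C)O | starting material
2 | (E)-1-(dimethylamino)-4-hydroxy-4-methylpent-1-en-3-one | CN(C)/C=C/C(=O)C(C)(C)O | intermediate (not isolated)
3 | 2,2-dimethylfuran-3(2H)-one | CC1(C)OC=CC1=O | intermediate
4 | 4-iodo-2,2-dimethylfuran-3(2H)-one | CC1(C)OC=C(I)C1=O | intermediate
5 | chloroacetaldehyde dimethyl acetal (2-chloro-1,1-dimethoxyethane) | COC(CCl)OC | starting material
6 | lithium methoxyacetylide | [Li]C#COC | intermediate (not isolated)
7 | tributyl(methoxyethynyl)stannane | CCCC[Sn](CCCC)(CCCC)C#COC | intermediate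
8 | 4-(methoxyethynyl)-2,2-dimethylfuran-3(2H)-one | COC#CC1=COC(C)(C)C1=O | intermediate
9 | cyclobutane-1,3-dione | O=C1CC(=O)C1 | starting material
10 | 3-methoxycyclobut-2-en-1-one | COC1=CC(=O)C1 | intermediate
11 | 3-methoxybuta-1,3-dien-1-one (vinylketene) | C=C(OC)C=C=O | intermediate (not isolated)
12 | 2-(5,5-dimethyl-4-oxo-4,5-dihydrofuran-3-yl)-3-methoxy-4-(1-methoxyvinyl)cyclobut-2-en-1-one, racemic | C=C(OC)C1C(=O)C(C2=COC(C)(C)C2=O)=C1OC | intermediate (not isolated)
13 | 2-(5,5-dimethyl-4-oxo-4,5-dihydrofuran-3-yl)-3,5-dimethoxyhexa-1,3,5-trien-1-one, ketene carbon and methoxyvinyl group cis on the central double bond | C=C(OC)/C=C(OC)\C(=C=O)C1=COC(C)(C)C1=O | intermediate (not isolated)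
14 | 2-(5,5-dimethyl-4-oxo-4,5-dihydrofuran-3-yl)-3,5-dimethoxycyclohexa-2,4-dien-1-one | O=C1CC(OC)=CC(OC)=C1C1=COC(C)(C)C1=O | intermediate (not isolated)
15 | 4-(2-hydroxy-4,6-dimethoxyphenyl)-2,2-dimethylfuran-3(2H)-one | COc1cc(O)c(C2=COC(C)(C)C2=O)c(OC)c1 | intermediate
16 | 2-(5,5-dimethyl-4-oxo-4,5-dihydrofuran-3-yl)-3,5-dimethoxyphenyl acetate | COc1cc(OC(C)=O)c(C2=COC(C)(C)C2=O)c(OC)c1 | intermediate (not isolated)
17 | difluoroboron chelate of 18 (boron bound to the C8a oxygen and the acetyl oxygen) | CC1=[O+][B-](F)(F)Oc2c1c(OC)cc(OC)c2C1=COC(C)(C)C1=O | intermediate (not isolated)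
18 | 4-(3-acetyl-2-hydroxy-4,6-dimethoxyphenyl)-2,2-dimethylfuran-3(2H)-one | CC(=O)c1c(O)c(C2=COC(C)(C)C2=O)c(OC)cc1OC | intermediate
19 | benzoyl chloride | O=C(Cl)c1ccccc1 | starting material
20 | 1-[3-(5,5-dimethyl-4-oxo-4,5-dihydrofuran-3-yl)-2-hydroxy-4,6-dimethoxyphenyl]-3-phenylpropane-1,3-dione | O=C(CC(=O)c1ccccc1)c1c(O)c(C2=COC(C)(C)C2=O)c(OC)cc1OC | intermediate
21 | tachrosin | COc1cc(OC)c2c(=O)cc(-c3ccccc3)oc2c1C1=COC(C)(C)C1=O | target

Total step count: 9. Longest linear sequence: 7 (steps 1, 2, 4, 6, 7, 8, 9).

Steps most likely to fail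

Step 6.
- **What may go wrong:** the donor-stabilised cyclobutenone may open only at temperatures where the ynol ether oligomerises. The cascade may stall before the second ring opening. The ketene may acylate the emerging phenol.
- **Fallback:** it sets out from 4 and comes back at 21. Ring A is taken ready-made and the C8–C4' bond is formed last by cross-coupling. Commercial 5,7-dimethoxyflavone is iodinated at its most nucleophilic ring A carbon (NIS, TFA, MeCN) to 8-iodo-5,7-dimethoxyflavone F1. Miyaura borylation (B2pin2, PdCl2(dppf), KOAc, dioxane, 90 °C) gives 5,7-dimethoxy-8-(4,4,5,5-tetramethyl-1,3,2-dioxaborolan-2-yl)flavone F2. Suzuki–Miyaura coupling of F2 with 4 (Pd(OAc)2, SPhos, K3PO4, PhMe with a little water, 80 °C) gives 21.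

Step 7.
- **What may go wrong:** acylation may compete at C6. Alternatively, acid may induce attack of the C8a oxygen on C5' with opening of the furanone ring.
- **Fallback:** it sets out from 15 and comes back at 21. The order of bond formation in ring C is reversed, so that the oxygen is tied up first and the acylation becomes intramolecular. The caesium phenoxide of 15 adds to ethyl 3-phenylpropiolate (Cs2CO3, DMF, 60 °C; anti oxa-Michael addition) to give ethyl (Z)-3-[2-(5,5-dimethyl-4-oxo-4,5-dihydrofuran-3-yl)-3,5-dimethoxyphenoxy]-3-phenylacrylate F3. Eaton's reagent (P2O5 in MeSO3H, 50 °C) then closes ring C by Friedel–Crafts acylation, as in the second half of a Simonis chromone synthesis. Only C4a is within reach.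

Step 4.
- **What may go wrong:** protodestannylation of 7, or hydration or carbonyl-assisted cyclisation of the electron-rich triple bond during coupling and purification.
- **Fallback:** it sets out from 4, comes back at 15, and gives up the benzannulation.
 - Commercial 3,5-dimethoxyphenol is protected (MOMCl, iPr2NEt, CH2Cl2) as 1,3-dimethoxy-5-(methoxymethoxy)benzene F4.
 - Directed ortho-lithiation between the MOM ether and a methoxy group (n-BuLi, THF, 0 °C), then 2-isopropoxy-4,4,5,5-tetramethyl-1,3,2-dioxaborolane, gives 2-[2,4-dimethoxy-6-(methoxymethoxy)phenyl]-4,4,5,5-tetramethyl-1,3,2-dioxaborolane F5.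
 - Suzuki–Miyaura coupling with 4 (Pd(OAc)2, SPhos, K3PO4, PhMe, 80 °C) gives 4-[2,4-dimethoxy-6-(methoxymethoxy)phenyl]-2,2-dimethylfuran-3(2H)-one F6.
 - Brief acetal exchange (cat. HCl, MeOH, rt) releases 15.

Further compounds
F1 | step 6 | 8-iodo-5,7-dimethoxyflavone | COc1cc(OC)c2c(=O)cc(-c3ccccc3)oc2c1I
F2 | step 6 | 5,7-dimethoxy-8-(4,4,5,5-tetramethyl-1,3,2-dioxaborolan-2-yl)flavone | COc1cc(OC)c2c(=O)cc(-c3ccccc3)oc2c1B1OC(C)(C)C(C)(C)O1
F3 | step 7 | ethyl (Z)-3-[2-(5,5-dimethyl-4-oxo-4,5-dihydrofuran-3-yl)-3,5-dimethoxyphenoxy]-3-phenylacrylate | CCOC(=O)/C=C(\Oc1cc(OC)cc(OC)c1C1=COC(C)(C)C1=O)c1ccccc1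
F4 | step 4 | 1,3-dimethoxy-5-(methoxymethoxy)benzene | COCOc1cc(OC)cc(OC)c1
F5 | step 4 | 2-[2,4-dimethoxy-6-(methoxymethoxy)phenyl]-4,4,5,5-tetramethyl-1,3,2-dioxaborolane | COCOc1cc(OC)cc(OC)c1B1OC(C)(C)C(C)(C)O1
F6 | step 4 | 4-[2,4-dimethoxy-6-(methoxymethoxy)phenyl]-2,2-dimethylfuran-3(2H)-one | COCOc1cc(OC)cc(OC)c1C1=COC(C)(C)C1=O
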